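The readings come from a simulation for an exercise; scatter was added.

Book the losses first and count what is left of the starting material, not what has been made: that is my reply to your request for a quick number on the new flask, and these are the grounds.

all flasks: partner 1.25 M
- Friday's: starting material 0.12 M; protic impurity 5 mM; initiator 5 mM; radical scavenger 2 mM; run made earlier
- Saturday's: starting material 0.19 M; protic impurity 5 mM; initiator 5 mM; radical scavenger 2 mM; run made earlier
- flask: starting material 0.25 M; protic impurity 5.00 mM; initiator 5.0 mM; radical scavenger 2.0 mM; time 12 d

| run | time / d | product / % | starting material / % |
|---|---|---|---|
| Friday's | 0.625 | 35 | 67 |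
| Friday's | 1.67 | 73 | 23 |
| Friday's | 3.00 | 87 | 9 |
| Friday's | 5.00 | 94 | 3 |
| Friday's | 8.00 | 93 | 3 |
| Friday's | 10.0 | 94 | 2 |
| Friday's | 12.0 | 93 | 0 |
| Saturday's | 0.625 | 33 | 67 |
| Saturday's | 1.67 | 74 | 20 |
| Saturday's | 3.00 | 87 | 13 |
| Saturday's | 5.00 | 92 | 5 |
| Saturday's | 8.00 | 93 | 0 |
| Saturday's | 10.0 | 93 | 2 |
| Saturday's | 12.0 | 98 | 3 |

(each reading ± 2 percentage points)

- steps that have been proposed: initiator -> 2 initiating radical; starting material + initiating radical -> chain carrier; partner + chain carrier -> product + initiating radical; 2 initiating radical -> ended chains A; radical scavenger + initiating radical -> ended chains B; starting material + protic impurity -> quenched substrate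

- product present at 12 d, in percent of the starting material charged
- starting material present at 12 d, in percent of the starting material charged
- quenched substrate present at 12 d, in percent of the starting material charged
- concentration of partner at 12 d, in M

Friday's and Saturday's percent curves lie on each other within the scatter, with 23% and 20% of the starting material left at 1.67 d, so I carry that curve over to the new flask. From 8.00 d on, the readings of starting material in both runs average 1.67%, and I take that as the part left at 12 d.

One loss does not follow the percent curve. If the protic impurity, the limiting reagent of its step, takes starting material one for one until it is used up, the percent lost is the quench share, [protic impurity] charged divided by [starting material] charged, which for the new flask is 2.00%. The same share gives 4.17% for Friday's run and 2.63% for Saturday's, while the unaccounted gaps at 10.0 d read 4.00% and 5.00%, which is as closely as readings of this scatter can speak. What remains is product, 96.3% by my reckoning, and with one partner spent for each product, [partner] ends at 1.01 M.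

Your forecast gives 95.5% product, 2.3% starting material, 2% quenched substrate and [partner] 1.011 M, holding that “the reaction reaches a dead end”. We differ in the starting material left and in the product that hangs on it, each by less than the scatter.

The flask gives 95.6% product, 2.37% starting material, 2.00% quenched substrate and [partner] 1.01 M.

    initiator → 2 initiating radical (k = 0.0300 h⁻¹)
    starting material + initiating radical → chain carrier (k = 7.60 × 10⁶ M⁻¹ h⁻¹)
    partner + chain carrier → product + initiating radical (k = 1.60 × 10⁶ M⁻¹ h⁻¹)
    2 initiating radical → ended chains A (k = 6.00 × 10⁸ M⁻¹ s⁻¹)
    radical scavenger + initiating radical → ended chains B (k = 5.70 × 10⁶ M⁻¹ s⁻¹)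
    starting material + protic impurity → quenched substrate (k = 5.80 M⁻¹ h⁻¹)

The quench share of 2.00% stands in this flask as its quenched substrate, and the same share reckons the neighbour flask with 0.50 M of partner, which holds 2.00% quenched substrate. For the forecast to fail, this flask's recipe would have to change: with all else held, its product moves by 5 points with initiator down at 2.94 mM or with protic impurity up at 17.8 mM, a quench share of 7.12%. At 0.850 d the flask's starting material has a half-life of 0.62 d by its step with initiating radical, shorter than the 0.96 d of the initiator by its decomposition. At 12.0 d the flask holds 0.018% of the initiator charged and 2.4% of the starting material charged.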